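We are asked how much ring stands after 2.0 d in three flasks that differ in their charge of substrate, and how that row runs from the dilute flask to the concentrated one.

| flask | substrate | remark | time |
|---|---|---|---|
| Thursday's | 3 mM | run made earlier |  |
| Saturday's | 16 mM | run made earlier |  |
| alpha | 6.0 mM |  | 2.0 d |
| gamma | 12 mM |  | 2.0 d |
| epsilon | 25 mM |  | 2.0 d |

| run | time / h | ring / % |
|---|---|---|
| Thursday's | 2.00 | 24 |
| Thursday's | 4.00 | 39 |
| Thursday's | 10.0 | 65 |
| Thursday's | 25.0 | 70 |
| Saturday's | 3.00 | 30 |
| Saturday's | 8.00 | 53 |
| Saturday's | 15.0 | 66 |
| Saturday's | 25.0 | 60 |

(scatter of a reading: 1.5 percentage points)

1. amount of ring at the end, in percent of the substrate charged for alpha, gamma, epsilon, in this order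
2. the shape of the row from first to last (rises all the way / rises, then falls / falls all the way / falls, then rises / hardly changes)

- "hardly changes" means that all values lie within two and a half points (for a concentration: within two and a half percent of the largest)

Both runs climb, and Saturday's falls back from 66 % to 60 % at its last reading, so ring is made from substrate and can be lost again, and Saturday's run, with the larger charge, ends lower than Thursday's. At the last reading, 25.0 h in both runs, Saturday's ring over Thursday's is 0.857. If ring is lost first order, its survival cancels in this ratio, which leaves the ratio of the shares of substrate that became ring. Our objection is that substrate may remain at that time. Thursday's first reading gives a first-order constant of 0.137 /h, which leaves about 3.25 % of the charge, a small remainder on both sides of the ratio.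

Now suppose substrate also goes by a path second order in itself. At concentration s, ring then takes one part in one plus b times s. Integrating from the charge down to nothing gives the share in closed form: the logarithm of one plus x, divided by x, where x is b times the charge. For small x this is one minus x over two, so the ratio gives 0.0220 /mM for b, a selectivity factor per unit of charge. But the expansion is crude for Saturday's run. Put back into the closed form, this b gives 0.885, and that gap to the reading is smaller than the ratio's scatter of 0.0282, so we keep it. Our shares are then 93.9 % for alpha and 79.7 % for epsilon. We commit to a falling row with epsilon over alpha at 0.848, and to no level.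

The forecast gives 44 %, 40 % and 33 %, so the row falls all the way, and it calls the side path behind Saturday's lower level “probably bimolecular oligomerisation of the substrate”. Its epsilon over alpha is 0.750, lower than ours.

The flask gives 51.9 %, 48.9 % and 43.6 %, so the row falls all the way.

    substrate → ring (k = 3.50 × 10⁻⁵ /s)
    2 substrate → open dimer (k = 3.50 × 10⁻⁴ /M/s)
    substrate + ring → side product (k = 4.00 × 10⁻⁵ /M/s)
    ring → over-reaction product (k = 4.10 × 10⁻⁶ /s)

In the flask, epsilon over alpha is 0.840. At the end, open dimer, counted as the substrate it holds, is 5.55 % in alpha and 18.8 % in epsilon. Carried to gamma, our b gives a share over alpha's of 0.945, and gamma's ring over alpha's is 0.942.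

The readings are calculated with constants of no real substance.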